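The retrosynthesis first removes the ring B benzyl ether and tert-butyl ester. It then cuts the C6–heptyl and C1–CO2H bonds of ring A together, then the diaryl ether bond from oxygen to C4 of ring B, and finally on ring B the benzylic CH2–hexyl bond, the C6–O bond and the C4–B (C4–Br) bond.
Enabling feature: in ring A the carboxyl carbon C1 lies between the aryloxy carbon C2 and the heptyl carbon C6. A C1–C6 aryne whose only direct neighbour is the C2 oxygen therefore accepts a carbon nucleophile at C6 and an electrophile at C1.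
Forward: both benzene rings are bought and no ring is built. Ring B is dressed from 3-methoxy-2-methylbenzoic acid (steps 1–6) and ring A is armed from 5-methoxyresorcinol (steps 7–8). The halves are joined through oxygen (step 9), the aryne step follows (step 10), and two deprotections finish the route.
The iodine site on ring A is fixed by the mirror symmetry of 2-iodo-5-methoxyresorcinol, not by a late metalation among three similar C–H positions.
The target has no stereocentre and no stereogenic double bond, so only regiochemistry has to be controlled.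
Key step: step 10

Assumption: heptylmagnesium bromide is taken as a commercial ether solution (otherwise made from 1-bromoheptane and magnesium); atom numbers are ring A C1 = carboxyl carbon, C2 = aryloxy, C4 = methoxy, C6 = heptyl, and ring B C1 = carboxyl carbon, C2 = heptyl, C3 = methoxy, C4 = aryloxy, C6 = hydroxyl.

Step 1
Reactants: 1 3-methoxy-2-methylbenzoic acid; 2 1-bromohexane
Product: 4 2-heptyl-3-methoxybenzoic acid, via dilithio dianion 3 (not isolated)
Conditions: LDA (2.2 equiv), THF, −78 → 0 °C; 2 (1.2 equiv), −78 °C → rt; aq. HCl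
Reagents that add atoms: none
Why: Lateral lithiation of an ortho-toluic acid: LDA should first form the carboxylate and then remove a proton of the flanked methyl group, and the benzylic dianion 3 is alkylated at carbon by the primary bromide in an SN2 reaction.

Step 2
Reactants: 4 2-heptyl-3-methoxybenzoic acid
Product: 5 4,6-dibromo-2-heptyl-3-methoxybenzoic acid
Conditions: Br2 (2.3 equiv), AcOH, dark, rt → 60 °C
Reagents that add atoms: bromine, BrBr
Why: Electrophilic aromatic bromination is governed by the methoxy group, which activates only its para carbon C6 and its free ortho carbon C4, whereas C5 is meta to it and the carboxyl carbon is not activated for ipso attack, so the reaction should stop at the 4,6-dibromide.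

Step 3
Reactants: 5 4,6-dibromo-2-heptyl-3-methoxybenzoic acid
Product: 6 4-bromo-2-heptyl-6-hydroxy-3-methoxybenzoic acid
Conditions: CuSO4·5H2O (10 mol %), pyridine (0.5 equiv), Na2CO3 (3 equiv), H2O, 95 °C; aq. HCl
Reagents that add atoms: water, O
Why: Carboxylate-assisted Ullmann-type hydroxylation: copper held by the carboxylate reaches only the neighbouring C6–Br bond, as in the classical selective substitution of 2,4-dihalobenzoic acids, so the C4 bromide should survive these weakly ligated aqueous conditions.

Step 4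
Reactants: 6 4-bromo-2-heptyl-6-hydroxy-3-methoxybenzoic acid
Product: 7 tert-butyl 4-bromo-2-heptyl-6-hydroxy-3-methoxybenzoate
Conditions: Cl3CC(=NH)OtBu (3 equiv), CH2Cl2–cyclohexane, rt
Reagents that add atoms: tert-butyl 2,2,2-trichloroacetimidate, CC(C)(C)OC(=N)C(Cl)(Cl)Cl
Why: Trichloroacetimidate esterification transfers a tert-butyl cation to the carboxylate oxygen and so needs no attack at the carbonyl carbon crowded by two ortho groups, while the hydrogen-bonded phenol is too poor a nucleophile to compete.

Step 5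
Reactants: 7 tert-butyl 4-bromo-2-heptyl-6-hydroxy-3-methoxybenzoate
Product: 8 tert-butyl 6-(benzyloxy)-4-bromo-2-heptyl-3-methoxybenzoate
Conditions: BnBr (1.2 equiv), K2CO3, DMF, 60 °C
Reagents that add atoms: benzyl bromide, BrCc1ccccc1
Why: Williamson ether synthesis on the phenoxide, which warm DMF frees from its hydrogen bond to the ester, while the hindered tert-butyl ester and the aryl bromide are inert to K2CO3.

Step 6
Reactants: 8 tert-butyl 6-(benzyloxy)-4-bromo-2-heptyl-3-methoxybenzoate
Product: 11 [5-(benzyloxy)-4-(tert-butoxycarbonyl)-3-heptyl-2-methoxyphenyl]boronic acid, via aryllithium 9 (not isolated), via lithium triisopropoxyborate 10 (not isolated)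
Conditions: B(OiPr)3 (1.5 equiv), then n-BuLi (1.1 equiv, added last), THF–toluene, −78 → −20 °C; 1 M HCl
Reagents that add atoms: triisopropyl borate, CC(C)OB(OC(C)C)OC(C)C; water, O
Why: Bromine–lithium exchange at −78 °C is faster than attack of n-BuLi on the borate or on the shielded tert-butyl ester, and because B(OiPr)3 is already present (in situ quench) aryllithium 9 is captured at once as ate complex 10, which mild acid hydrolyses to the boronic acid.

Step 7
Reactants: 12 5-methoxyresorcinol
Product: 13 2-iodo-5-methoxybenzene-1,3-diol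
Conditions: I2 (1.0 equiv), NaHCO3 (1.1 equiv), H2O, 0 °C → rt
Reagents that add atoms: iodine, II
Why: Electrophilic iodination of resorcinols with I2 in aqueous NaHCO3 is known to favour the carbon between the two hydroxyl groups, here also para to methoxy, and the mirror-symmetric product fixes the place of iodine relative to both oxygens.

Step 8
Reactants: 13 2-iodo-5-methoxybenzene-1,3-diol
Product: 14 3-hydroxy-2-iodo-5-methoxyphenyl 4-chlorobenzenesulfonate
Conditions: 4-ClC6H4SO2Cl (0.95 equiv, slow addition), Et3N (1.1 equiv), CH2Cl2, 0 °C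
Reagents that add atoms: 4-chlorobenzenesulfonyl chloride, O=S(=O)(Cl)c1ccc(Cl)cc1
Why: O-Sulfonylation of one of two equivalent phenols raises no regiochemical issue, and slow addition of slightly less than one equivalent of the sulfonyl chloride should hold double sulfonylation down while unreacted 13 is recovered.

Step 9
Reactants: 11 [5-(benzyloxy)-4-(tert-butoxycarbonyl)-3-heptyl-2-methoxyphenyl]boronic acid; 14 3-hydroxy-2-iodo-5-methoxyphenyl 4-chlorobenzenesulfonate
Product: 15 tert-butyl 6-(benzyloxy)-4-{3-[(4-chlorophenyl)sulfonyloxy]-2-iodo-5-methoxyphenoxy}-2-heptyl-3-methoxybenzoate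
Conditions: 11 (1.5 equiv), Cu(OAc)2 (1.0 equiv), pyridine (5 equiv), 4 Å molecular sieves, CH2Cl2, dry air, rt
Reagents that add atoms: none
Why: Chan–Lam coupling: the aryl group passes from boron to a copper phenoxide, oxidation to trivalent copper with air as terminal oxidant triggers C–O reductive elimination at room temperature, and phenols flanked by ortho iodine are proven partners whose carbon–iodine bond, like the sulfonate, is left alone under these amine-buffered conditions.

Step 10
Reactants: 15 tert-butyl 6-(benzyloxy)-4-{3-[(4-chlorophenyl)sulfonyloxy]-2-iodo-5-methoxyphenoxy}-2-heptyl-3-methoxybenzoate; 16 heptylmagnesium bromide; 17 carbon dioxide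
Product: 21 2-[5-(benzyloxy)-4-(tert-butoxycarbonyl)-3-heptyl-2-methoxyphenoxy]-6-heptyl-4-methoxybenzoic acid, via magnesiated sulfonate 18 (not isolated), via C1-C6 aryne 19 (not isolated), via C1 arylmagnesium bromide 20 (not isolated)
Conditions: iPrMgCl (1.05 equiv), THF, −78 °C; 16 (3.5 equiv), −78 → 0 °C; 17 (dry gas), −20 °C → rt; 1 M HCl
Reagents that add atoms: none
Why: iPrMgCl exchanges the iodine on C1, which two flanking oxygens activate, to give 18, stable at −78 °C, and on warming 18 expels the 4-chlorobenzenesulfonate from C6 (a far better leaving group than the aryloxide on C2) and releases aryne 19. The excess of 16 carbomagnesiates the strained triple bond to give 20, and CO2 turns the C1–Mg bond into the carboxylate, so the C6–heptyl and C1–carboxyl bonds arise in one flask. The closest known reaction type is the addition of alkyllithium or alkylmagnesium reagents to 3-alkoxyarynes followed by carboxylation, the established entry to 6-alkylsalicylic and 6-alkyl-2,4-dialkoxybenzoic acids, combined here with aryne release from 2-iodoaryl sulfonates by halogen–magnesium exchange. No ring is closed and no stereocentre is formed. The step needs regioselectivity, and the sigma-withdrawing oxygen on C2 secures it by distorting the aryne so that C6 is the more linear, more electrophilic carbon and the developing carbanion rests on C1 beside that oxygen, while the C4 methoxy group (meta to C6, para to C1) exerts only a weak opposing pull. It also needs chemoselectivity: the ring B tert-butyl ester is shielded on both sides by heptyl and benzyloxy and should ignore both Grignard reagents up to 0 °C, and the high concentration of 16 should outrun capture of the aryne by the ring B methoxy oxygen.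

Step 11
Reactants: 21 2-[5-(benzyloxy)-4-(tert-butoxycarbonyl)-3-heptyl-2-methoxyphenoxy]-6-heptyl-4-methoxybenzoic acid
Product: 22 6-(benzyloxy)-4-(2-carboxy-3-heptyl-5-methoxyphenoxy)-2-heptyl-3-methoxybenzoic acid
Conditions: TFA–CH2Cl2 (1:4), 0 °C → rt
Reagents that add atoms: none
Why: Acidolysis of the tert-butyl ester by alkyl–oxygen cleavage (loss of the tert-butyl cation as 2-methylpropene) needs no access to the hindered carbonyl group, and cold dilute TFA should spare the benzyl ether, the methyl ethers and both electron-rich carboxyl groups.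

Step 12
Reactants: 22 6-(benzyloxy)-4-(2-carboxy-3-heptyl-5-methoxyphenoxy)-2-heptyl-3-methoxybenzoic acid
Product: 23 4-(2-carboxy-3-heptyl-5-methoxyphenoxy)-2-heptyl-6-hydroxy-3-methoxybenzoic acid (CNP0151337.0)
Conditions: H2 (1 atm), Pd/C (10 wt %), EtOAc, rt
Reagents that add atoms: none
Why: Catalytic hydrogenolysis cleaves the benzylic C–O bond under neutral conditions, the safest last step for a salicylic acid prone to acid- or heat-induced decarboxylation, and nothing else in 22 is reducible.

Compound list
1 | 3-methoxy-2-methylbenzoic acid | COc1cccc(C(=O)O)c1C | starting material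
2 | 1-bromohexane | CCCCCCBr | starting material
3 | lithium 2-(lithiomethyl)-3-methoxybenzoate | [Li]Cc1c(OC)cccc1C(=O)O[Li] | intermediate
4 | 2-heptyl-3-methoxybenzoic acid | CCCCCCCc1c(OC)cccc1C(=O)O | intermediate
5 | 4,6-dibromo-2-heptyl-3-methoxybenzoic acid | CCCCCCCc1c(OC)c(Br)cc(Br)c1C(=O)O | intermediate
6 | 4-bromo-2-heptyl-6-hydroxy-3-methoxybenzoic acid | CCCCCCCc1c(OC)c(Br)cc(O)c1C(=O)O | intermediate
7 | tert-butyl 4-bromo-2-heptyl-6-hydroxy-3-methoxybenzoate | CCCCCCCc1c(OC)c(Br)cc(O)c1C(=O)OC(C)(C)C | intermediate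
8 | tert-butyl 6-(benzyloxy)-4-bromo-2-heptyl-3-methoxybenzoate | CCCCCCCc1c(OC)c(Br)cc(OCc2ccccc2)c1C(=O)OC(C)(C)C | intermediate
9 | tert-butyl 6-(benzyloxy)-2-heptyl-4-lithio-3-methoxybenzoate | CCCCCCCc1c(OC)c([Li])cc(OCc2ccccc2)c1C(=O)OC(C)(C)C | intermediate
10 | lithium [5-(benzyloxy)-4-(tert-butoxycarbonyl)-3-heptyl-2-methoxyphenyl]triisopropoxyborate | CCCCCCCc1c(OC)c([B-](OC(C)C)(OC(C)C)OC(C)C)cc(OCc2ccccc2)c1C(=O)OC(C)(C)C.[Li+] | intermediate
11 | [5-(benzyloxy)-4-(tert-butoxycarbonyl)-3-heptyl-2-methoxyphenyl]boronic acid | CCCCCCCc1c(OC)c(B(O)O)cc(OCc2ccccc2)c1C(=O)OC(C)(C)C | intermediate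
12 | 5-methoxyresorcinol | COc1cc(O)cc(O)c1 | starting material
13 | 2-iodo-5-methoxybenzene-1,3-diol | COc1cc(O)c(I)c(O)c1 | intermediate
14 | 3-hydroxy-2-iodo-5-methoxyphenyl 4-chlorobenzenesulfonate | COc1cc(O)c(I)c(OS(=O)(=O)c2ccc(Cl)cc2)c1 | intermediate
15 | tert-butyl 6-(benzyloxy)-4-{3-[(4-chlorophenyl)sulfonyloxy]-2-iodo-5-methoxyphenoxy}-2-heptyl-3-methoxybenzoate | COc1cc(OS(=O)(=O)c2ccc(Cl)cc2)c(I)c(Oc2cc(OCc3ccccc3)c(C(=O)OC(C)(C)C)c(CCCCCCC)c2OC)c1 | intermediate
16 | heptylmagnesium bromide | CCCCCCC[Mg]Br | starting material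
17 | carbon dioxide | O=C=O | starting material
18 | ring A C1 chloromagnesium derivative of 15 (iodine replaced by MgCl) | COc1cc(OS(=O)(=O)c2ccc(Cl)cc2)c([Mg]Cl)c(Oc2cc(OCc3ccccc3)c(C(=O)OC(C)(C)C)c(CCCCCCC)c2OC)c1 | intermediate
19 | ring A C1–C6 aryne (3-aryloxy-5-methoxybenzyne carrying protected ring B) | COC1=CC#CC(Oc2cc(OCc3ccccc3)c(C(=O)OC(C)(C)C)c(CCCCCCC)c2OC)=C1 | intermediate
20 | ring A C1 bromomagnesium adduct (heptyl on C6) | CCCCCCCc1cc(OC)cc(Oc2cc(OCc3ccccc3)c(C(=O)OC(C)(C)C)c(CCCCCCC)c2OC)c1[Mg]Br | intermediate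
21 | 2-[5-(benzyloxy)-4-(tert-butoxycarbonyl)-3-heptyl-2-methoxyphenoxy]-6-heptyl-4-methoxybenzoic acid | CCCCCCCc1cc(OC)cc(Oc2cc(OCc3ccccc3)c(C(=O)OC(C)(C)C)c(CCCCCCC)c2OC)c1C(=O)O | intermediate
22 | 6-(benzyloxy)-4-(2-carboxy-3-heptyl-5-methoxyphenoxy)-2-heptyl-3-methoxybenzoic acid | CCCCCCCc1cc(OC)cc(Oc2cc(OCc3ccccc3)c(C(=O)O)c(CCCCCCC)c2OC)c1C(=O)O | intermediate
23 | 4-(2-carboxy-3-heptyl-5-methoxyphenoxy)-2-heptyl-6-hydroxy-3-methoxybenzoic acid | CCCCCCCc1cc(OC)cc(Oc2cc(O)c(C(=O)O)c(CCCCCCC)c2OC)c1C(=O)O | target

Total step count: 12. Longest linear sequence: 10 steps (steps 1–6, then 9–12); steps 7–8 form the short ring A branch.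

Steps most likely to fail

Step 10 (aryne three-component reaction). Several processes could cut into the reaction:
- The Grignard reagents may attack the sulfonate sulfur before exchange is complete.
- The aryne may be captured by the neighbouring ring B methoxy oxygen.
- Regiocontrol may erode.
- The crowded arylmagnesium 20 may be protonated before it is carboxylated.

The fallback runs the same three-component reaction before the ether is made, on a substrate that carries no ring B.
- It sets out from 14. Benzylation (BnBr, K2CO3, acetone) gives 3-(benzyloxy)-2-iodo-5-methoxyphenyl 4-chlorobenzenesulfonate F1.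
- The conditions of step 10 with 16 and 17 should turn F1 into 2-(benzyloxy)-6-heptyl-4-methoxybenzoic acid F2.
- Trichloroacetimidate esterification as in step 4 gives tert-butyl 2-(benzyloxy)-6-heptyl-4-methoxybenzoate F3.
- Hydrogenolysis frees tert-butyl 2-heptyl-6-hydroxy-4-methoxybenzoate F4.
- No aryl iodide is present any longer, so an Ullmann ether synthesis with bromide 8 (CuI, N,N-dimethylglycine, Cs2CO3, dioxane, 100 °C) gives tert-butyl 6-(benzyloxy)-4-[2-(tert-butoxycarbonyl)-3-heptyl-5-methoxyphenoxy]-2-heptyl-3-methoxybenzoate F5.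
- TFA as in step 11 removes both tert-butyl esters and brings the route back at 22.

Step 9 (Chan–Lam coupling). Three processes may starve the coupling: slow boron-to-copper transfer from the ortho-methoxy boronic acid, its protodeboronation or oxidative hydroxylation, and the low nucleophilicity of the acidic, iodine-flanked phenol. The fallback reverses the polarity of the ether synthesis and builds an isomeric aryne precursor.
- It sets out from 11. H2O2 and NaOH in THF oxidise the carbon–boron bond to tert-butyl 6-(benzyloxy)-2-heptyl-4-hydroxy-3-methoxybenzoate F6.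
- The phenoxide of F6 displaces fluoride from 2-fluoro-4-methoxybenzaldehyde (K2CO3, DMF, 110 °C, SNAr ortho to the formyl group) to give tert-butyl 6-(benzyloxy)-4-(2-formyl-5-methoxyphenoxy)-2-heptyl-3-methoxybenzoate F7.
- Baeyer–Villiger oxidation with mCPBA gives tert-butyl 6-(benzyloxy)-4-[2-(formyloxy)-5-methoxyphenoxy]-2-heptyl-3-methoxybenzoate F8.
- K2CO3 in methanol frees tert-butyl 6-(benzyloxy)-2-heptyl-4-(2-hydroxy-5-methoxyphenoxy)-3-methoxybenzoate F9.
- The phenoxide of F9 has one free ortho carbon and a blocked para carbon, so I2 and NaHCO3 in aqueous THF should give tert-butyl 6-(benzyloxy)-2-heptyl-4-(2-hydroxy-3-iodo-5-methoxyphenoxy)-3-methoxybenzoate F10.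
- Sulfonylation as in step 8 with added DMAP gives tert-butyl 6-(benzyloxy)-4-{2-[(4-chlorophenyl)sulfonyloxy]-3-iodo-5-methoxyphenoxy}-2-heptyl-3-methoxybenzoate F11.
- In F11 the iodine sits on C6 and the sulfonate on C1 of ring A. The conditions of step 10 therefore release the same aryne, and the route is rejoined at 19 and hence at 21.

Step 7 (iodination of 5-methoxyresorcinol). Iodination at the carbons next to the methoxy group, or multiple iodination of this very electron-rich ring, would erode the symmetric product on which the regiochemistry of the aryne precursor depends. The fallback replaces electrophilic substitution by directed ortho-metalation.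
- From 12, MOMCl and iPr2NEt in CH2Cl2 give 1-methoxy-3,5-bis(methoxymethoxy)benzene F12.
- n-BuLi in THF at 0 °C lithiates the carbon between the two chelating acetal oxygens, and I2 gives 2-iodo-5-methoxy-1,3-bis(methoxymethoxy)benzene F13.
- Catalytic HCl in methanol at room temperature removes both acetals and returns to the route at 13.

Further compounds
F1 | step 10 | 3-(benzyloxy)-2-iodo-5-methoxyphenyl 4-chlorobenzenesulfonate | COc1cc(OCc2ccccc2)c(I)c(OS(=O)(=O)c2ccc(Cl)cc2)c1
F2 | step 10 | 2-(benzyloxy)-6-heptyl-4-methoxybenzoic acid | CCCCCCCc1cc(OC)cc(OCc2ccccc2)c1C(=O)O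
F3 | step 10 | tert-butyl 2-(benzyloxy)-6-heptyl-4-methoxybenzoate | CCCCCCCc1cc(OC)cc(OCc2ccccc2)c1C(=O)OC(C)(C)C
F4 | step 10 | tert-butyl 2-heptyl-6-hydroxy-4-methoxybenzoate | CCCCCCCc1cc(OC)cc(O)c1C(=O)OC(C)(C)C
F5 | step 10 | tert-butyl 6-(benzyloxy)-4-[2-(tert-butoxycarbonyl)-3-heptyl-5-methoxyphenoxy]-2-heptyl-3-methoxybenzoate | CCCCCCCc1cc(OC)cc(Oc2cc(OCc3ccccc3)c(C(=O)OC(C)(C)C)c(CCCCCCC)c2OC)c1C(=O)OC(C)(C)C
F6 | step 9 | tert-butyl 6-(benzyloxy)-2-heptyl-4-hydroxy-3-methoxybenzoate | CCCCCCCc1c(OC)c(O)cc(OCc2ccccc2)c1C(=O)OC(C)(C)C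
F7 | step 9 | tert-butyl 6-(benzyloxy)-4-(2-formyl-5-methoxyphenoxy)-2-heptyl-3-methoxybenzoate | COc1ccc(C=O)c(Oc2cc(OCc3ccccc3)c(C(=O)OC(C)(C)C)c(CCCCCCC)c2OC)c1
F8 | step 9 | tert-butyl 6-(benzyloxy)-4-[2-(formyloxy)-5-methoxyphenoxy]-2-heptyl-3-methoxybenzoate | COc1ccc(OC=O)c(Oc2cc(OCc3ccccc3)c(C(=O)OC(C)(C)C)c(CCCCCCC)c2OC)c1
F9 | step 9 | tert-butyl 6-(benzyloxy)-2-heptyl-4-(2-hydroxy-5-methoxyphenoxy)-3-methoxybenzoate | COc1ccc(O)c(Oc2cc(OCc3ccccc3)c(C(=O)OC(C)(C)C)c(CCCCCCC)c2OC)c1
F10 | step 9 | tert-butyl 6-(benzyloxy)-2-heptyl-4-(2-hydroxy-3-iodo-5-methoxyphenoxy)-3-methoxybenzoate | COc1cc(I)c(O)c(Oc2cc(OCc3ccccc3)c(C(=O)OC(C)(C)C)c(CCCCCCC)c2OC)c1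
F11 | step 9 | tert-butyl 6-(benzyloxy)-4-{2-[(4-chlorophenyl)sulfonyloxy]-3-iodo-5-methoxyphenoxy}-2-heptyl-3-methoxybenzoate | COc1cc(I)c(OS(=O)(=O)c2ccc(Cl)cc2)c(Oc2cc(OCc3ccccc3)c(C(=O)OC(C)(C)C)c(CCCCCCC)c2OC)c1
F12 | step 7 | 1-methoxy-3,5-bis(methoxymethoxy)benzene | COCOc1cc(OC)cc(OCOC)c1
F13 | step 7 | 2-iodo-5-methoxy-1,3-bis(methoxymethoxy)benzene | COCOc1cc(OC)cc(OCOC)c1I
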